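0.301 powers of ten of catalyst separate epsilon from the other runs, and that small step carries the argument.

common to all: substrate 0.80 M; impurity 0.59 mM

| flask | partner | free catalyst | remark |
|---|---|---|---|
| eta | 0.48 M | 2.6 mM | run made earlier |
| delta | 1.9 M | 2.6 mM | run made earlier |
| epsilon | 0.96 M | 1.3 mM | run made earlier |
| flask | 0.960 M | 2.6 mM |  |

| run | time / h | product / % | substrate / % |
|---|---|---|---|
| eta | 2.50 | 2.7 | 97.1 |
| eta | 5.00 | 4.8 | 96.0 |
| eta | 8.00 | 8.0 | 93.0 |
| eta | 15.0 | 12.7 | 86.7 |
| eta | 30.0 | 23.7 | 75.5 |
| delta | 2.50 | 2.6 | 97.8 |
| delta | 5.00 | 5.0 | 95.2 |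
| delta | 8.00 | 7.7 | 91.5 |
| delta | 15.0 | 14.4 | 86.0 |
| delta | 30.0 | 26.3 | 73.3 |
| epsilon | 6.00 | 2.7 | 97.4 |
| epsilon | 12.0 | 6.0 | 95.0 |
| epsilon | 20.0 | 8.3 | 91.1 |
| epsilon | 25.0 | 9.9 | 89.5 |
| epsilon | 30.0 | 12.8 | 87.0 |

(standard deviation of a reading: 0.5 percentage points)

- the numbers in the tables scatter by 0.5 percentage points (one standard deviation)

- factor on the rate of making product when 20 % of the substrate are converted if partner is charged twice over
- factor on the rate when 20 % of the substrate are converted if free catalyst is charged at 12 mM instead

The partner charge of the flask, 0.960 M, stands close to the geometric mean of eta and delta, so the mean of their product readings at 30.0 h, 25.0 % of the substrate charged, can serve for it. But epsilon, with half the catalyst, shows 12.8 %. Powers of ten gained in product at that time per power of ten in charge give 0.966, the reading of the order in catalyst. So 12 mM multiplies the rate by 4.38 in this reckoning, less than the forecast says.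

The same rule from eta to delta gives a partner order of 0.0757. At 20 % conversion, with one partner taken per substrate, a double charge holds 2.20 times the partner, so the rate gains 1.06.

The forecast gives 1.03 for the double partner charge, less than this reckoning, and 4.8 for the catalyst, more than this reckoning, and calls the catalyst dependence “roughly first order”.

The simulation gives 1.08 and 5.42.

    substrate + catalyst intermediate B ⇌ catalyst intermediate C (K = 6.90 M⁻¹, k = 0.300 M⁻¹ min⁻¹)
    catalyst intermediate A → catalyst intermediate B (k = 0.700 min⁻¹)
    free catalyst + impurity → spent catalyst (k = 140 M⁻¹ min⁻¹)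
    partner + free catalyst → catalyst intermediate A (k = 16.0 M⁻¹ min⁻¹)
    catalyst intermediate D → free catalyst + product (k = 0.110 min⁻¹)
    catalyst intermediate C → catalyst intermediate D (k = 0.260 min⁻¹)

Carried from epsilon, the order 0.966 puts this flask at 20 % conversion after 24.0 h, and the flask is there after 23.0 h; the flask at 12 mM has the simulated factor 5.42, against 4.38 from that order. After 25.0 h this flask holds 35.8 % of its catalyst as catalyst intermediate D and 5.62 % as catalyst intermediate A, a factor of 6.37. The half-life of catalyst intermediate D by its own step, 6.30 min, stands against 0.990 min for catalyst intermediate A by its own step, a factor of 6.36.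

(Readings and results are calculated for substances that don't exist, and the scatter is random.)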